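Assumption (remark on the chemistry): the SMILES fixes the C1 ester as the (2R)-2-methylbutanoate; (2R)-2-methylbutanoic acid and (2E)-3-methylpent-2-enoic acid are taken as purchasable single isomers.

## Structural features

The target is a trans-fused hydrindan-2-one in which ring A is the cyclopentanone (C1, C2, C3, C3a, C7a) and ring B the cyclohexane (C3a, C4, C5, C6, C7, C7a), joined through the C3a–C7a bond with anti hydrogens. Ring B carries an equatorial isopropyl group at C4, an exocyclic methylene at C7 and, next to it at C6, an axial (2E)-3-methylpent-2-enoate. Ring A carries the C2 ketone flanked by a (2R)-2-methylbutanoyloxy group at C1 and a (1S)-1-acetoxyethyl arm at C3. The six ring stereocentres are 1R,3R,3aR,4R,6S,7aS: C4, C3a, C3 and the side-arm carbinol C1' form one contiguous run, C3a, C7a and C1 a second, and C6 stands alone behind the sp2 carbon C7. The fragile points are the β-acetoxy ketone (E1cB loss of acetate), the epimerisable α-acyloxy ketone at C1 (its ester is pseudo-axial and cis to C7), the allylic ester beside the exocyclic alkene, and three different esters that exclude strong base late in the route. The real difficulty is to set the C4/C3a/C7a triad with the trans fusion and then to place three differentiated oxygen functions with control at C1, C1' and C6. The key step exploits the fact that C4 (isopropyl trans to the C3a–C3 bond), C3a and C7a (trans fusion) carry exactly the pattern an (E)-dienophile leaves in a [4+2] cycloaddition, with C1–C2–C3 of ring A as the three-atom tether and the C6–C7 alkene of the adduct as the handle for the methylene and the allylic ester.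

## Logic of the disconnections

32 ⇒ 30 + 31. The C6–O acyl bond is cut first because the unsaturated acyl group is the ester most easily isomerised, so it should see the fewest steps. This leaves one free hydroxyl. The forward step must acylate an axial allylic alcohol without eliminating the acetate.

30 ⇒ 29. The C7=CH2 / C6–OH pair is traced back to a C6–C7 epoxide (C7–O bond and one methyl C–H are exchanged for the alkene). This returns the ring alkene of the cycloadduct and fixes C6 through the epoxide face. The forward step must be neutral, because two base-sensitive ketone esters are present.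

29 ⇒ 27 + 28. The C1–O bond is cut with inversion, because the cycloaddition can only deliver the C1 oxygen on the α-face. Esterification and inversion become one operation. The forward step is an SN2 displacement at a hindered α-keto carbinol.

27 ⇒ 26. The epoxide C–O bonds are removed to give the ring alkene. The free α-hydroxyl at C1 is kept at this stage so that it can steer the oxidant to the α-face before it is inverted.

26 ⇒ 25 ⇒ 24. The silyl ether and the acetate are adjusted (O–Si and O–acyl bonds). The acetate must be on before the hydroxyl at C1 is freed, so that only one hydroxyl enters the Mitsunobu step.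

24 ⇒ 20 + 21. The C3–C1' bond is cut (aldol). This removes two stereocentres and the whole side arm. The forward step must enolise towards C3 only, add anti to the C3a–C4 bond and give the syn aldol.

20 ⇒ 19 ⇒ 18 ⇒ 17. These are functional-group changes. The C2 ketone comes from the thioacetal (two C–S bonds), and the isopropyl group from the acetyl group by way of the isopropenyl group. The thioacetal must stay until the methyl ketone has been methylenated, so that only one carbonyl group is ever free.

17 ⇒ 16. The C3a–C7a and C4–C5 bonds are cut in a retro-[4+2]. Both rings and three stereocentres disappear and an acyclic trienone with one stereocentre remains. The structures of 16 and 17 were checked against 32: C4, C3a and C7a of 17 match 32 and C1 is epimeric, as the allylic-strain model requires, so neither skeleton needs correction. The forward step needs endo and diene-face selectivity.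

16 ⇒ 14 + 15. The enone C=C bond is cut (Wittig). The dienophile is attached last, so that the reactive trienone does not have to survive other steps.

14 ⇒ 12 ⇒ 11 ⇒ 10 ⇒ 9. These are aldehyde unmasking, silylation and an oxidation/asymmetric reduction pair at the carbinol (C–O and C–H bonds only). The one design change is made here: the acetal is opened without protic acid, because the dienylic silyl ether beside the thioacetal is an ionisable position. The reduction must distinguish a fully substituted thioacetal carbon from a dienyl group.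

9 ⇒ 4 + 7. The bond between the thioacetal carbon and the carbinol carbon is cut (acyl-anion addition). It joins the tether to the diene. The forward step must be a 1,2-addition.

4 ⇒ 1 + 2 and 7 ⇒ 6 ⇒ 5. A C–C bond at the thioacetal carbon is cut (alkylation). The dienal is traced to a commercial enynol whose (E)-alkene already holds the diene geometry needed for the allylic-strain control.

## Other disconnections considered

Alternative 1: The cut is the C6–C7 bond of ring B.
- Forward step: the ynal A1 (a cyclopentanone with an ethynyl group at C7a and the aldehyde chain at C3a) would be cyclised with Ni(COD)2, an N-heterocyclic carbene and Et3SiH. Zerovalent nickel couples alkyne and aldehyde oxidatively, the silane cleaves the Ni–O bond, and reductive elimination gives A2.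
- In its favour: the exocyclic methylene and the C6 oxygen appear in the ring-closing step itself, where the chosen plan spends two steps (27, 30). On this point the alternative is the better. The conditions are neutral and spare the ketone.
- Against it: only one ring, one C–C bond and one stereocentre are made. C7a, C3a, C4, C3 and C1' must all be present in A1, set on a monocyclic ketone with C4 outside the ring. The C6 oxygen comes out equatorial and needs inversion (equal to the chosen plan, one Mitsunobu inversion each). C1 has no oxygen, so a late α-hydroxylation must deliver the less favoured pseudo-axial group.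
- Comparison: A2 is closer to 32 in ring B than 17, but further in ring A. The mechanism is a metal-mediated reductive coupling against a pericyclic step with three stereocentres. The step saving at C6/C7 is likely lost in the construction of A1.

Alternative 2: The cut is the C3–C3a bond of ring A.
- Forward step: the diazo keto ester A4 with Rh2(OAc)4 would give a rhodium carbenoid that inserts 1,5 into the equatorial C–H bond at the future C3a with retention, giving A5.
- In its favour: ring B and the isopropyl group come from the achiral ketone A3, so the two steps from acetyl to isopropyl are saved (better than the chosen plan). The C1 oxygen is already in the target configuration, so no inversion is needed (better). Insertion into an equatorial C–H bond is a reliable way to a trans fusion (equal).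
- Against it: A3 must be desymmetrised and C7a/C1 set before the key step. The carbenoid may also attack the activated C–H bonds of the dioxolane, and the C3a–H bond is shielded by the neighbouring isopropyl group. Turning the ester of A5 into the (1S)-acetoxyethyl arm beside a ring ketone costs several redox steps, where 24 is reached in one C–C bond formation. Ring B still needs oxygen at C6 and a methylene at C7 through a ketone that can epimerise C7a.
- Comparison: the starting material is simpler, but one bond and one ring are formed per key step and the endgame is longer on both rings.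

Alternative 3: The cuts are C3a–C7a, C2–C3 and C1–C2.
- Forward step: the enyne A6 with Co2(CO)8 and an amine N-oxide would form the alkyne–hexacarbonyldicobalt complex, insert the vinyl group and CO, and give the cyclopentenone A7.
- In its favour: three C–C bonds and both rings form in one step (better than the two bonds of step 10). The C6 oxygen is already correct and C4 and C1' are set by acyclic methods (equal or better at C6). The CH2O group at C7 is a precursor of the methylene.
- Against it: closing a six-membered ring from a 1,7-enyne is the slow case of this reaction and leans on the acetonide. A7 has a tetrasubstituted C3=C3a enone, so C3a and C3 must be set by a conjugate reduction that has to give the trans fusion without expelling the β-silyloxy group from the enolate. C1 oxygen must be added late, and the face at C7a depends on remote control.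
- Comparison: bond count per step is higher, but the stereochemical work deferred to after the key step (reduction, C1 oxidation, acetonide removal, elimination) is greater than in the chosen plan.

Key step: step 10

## Route

Step 1
Reactants: 1 1,3-dithiane; 2 2-bromo-1,1-diethoxyethane
Product: 4 2-(2,2-diethoxyethyl)-1,3-dithiane, via 2-lithio-1,3-dithiane 3 (not isolated)
Conditions: n-BuLi, THF, −30 °C; then 2, −78 °C → rt
Reagents that add atoms: none
Why: Corey–Seebach alkylation of the sulfur-stabilised carbanion at a primary bromide; the acetal carries the future dienophile carbons in masked form.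

Step 2
Reactants: 5 (2E)-3-methylpent-2-en-4-yn-1-ol
Product: 6 (2E)-3-methylpenta-2,4-dien-1-ol
Conditions: H2 (1 atm), Pd/CaCO3 poisoned with Pb(OAc)2, quinoline, EtOAc, 0 °C
Reagents that add atoms: none
Why: Lindlar-type semihydrogenation of the terminal alkyne of a conjugated enyne should stop at the vinyl group; the trisubstituted (E)-alkene is untouched, so the diene geometry is fixed by 5.

Step 3
Reactants: 6 (2E)-3-methylpenta-2,4-dien-1-ol
Product: 7 (2E)-3-methylpenta-2,4-dienal
Conditions: MnO2, CH2Cl2, rt; filtrate used directly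
Reagents that add atoms: none
Why: MnO2 oxidises allylic alcohols selectively and without acid or base; the volatile, dimerisation-prone dienal is carried on as a solution.

Step 4
Reactants: 4 2-(2,2-diethoxyethyl)-1,3-dithiane; 7 (2E)-3-methylpenta-2,4-dienal
Product: 9 rac-(2E)-1-[2-(2,2-diethoxyethyl)-1,3-dithian-2-yl]-3-methylpenta-2,4-dien-1-ol, via 2-lithio-2-(2,2-diethoxyethyl)-1,3-dithiane 8 (not isolated)
Conditions: n-BuLi, THF, −25 °C; then 7, −78 °C; then H2O
Reagents that add atoms: none
Why: Corey–Seebach acyl-anion addition; in THF without polar additives the lithiated thioacetal should add 1,2 to the enal, and the β,β-disubstitution of 7 disfavours conjugate addition. The carbinol is racemic at this stage.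

Step 5
Reactants: 9 rac-(2E)-1-[2-(2,2-diethoxyethyl)-1,3-dithian-2-yl]-3-methylpenta-2,4-dien-1-ol
Product: 10 (2E)-1-[2-(2,2-diethoxyethyl)-1,3-dithian-2-yl]-3-methylpenta-2,4-dien-1-one
Conditions: MnO2, CH2Cl2, rt
Reagents that add atoms: none
Why: allylic oxidation with MnO2 leaves the thioacetal sulfur and the acetal alone and erases the uncontrolled carbinol centre.

Step 6
Reactants: 10 (2E)-1-[2-(2,2-diethoxyethyl)-1,3-dithian-2-yl]-3-methylpenta-2,4-dien-1-one
Product: 11 (1S,2E)-1-[2-(2,2-diethoxyethyl)-1,3-dithian-2-yl]-3-methylpenta-2,4-dien-1-ol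
Conditions: (R)-Me-CBS oxazaborolidine (0.3 equiv), catecholborane, toluene, −78 °C; then MeOH, aq. NaOH
Reagents that add atoms: none
Why: CBS reduction of a 2-acyl-1,3-dithiane; the fully substituted thioacetal carbon should act as the large group, so the (R)-catalyst delivers hydride to the Re face and gives the (S)-carbinol. Catecholborane at −78 °C reduces 1,2 and does not hydroborate the diene.

Step 7
Reactants: 11 (1S,2E)-1-[2-(2,2-diethoxyethyl)-1,3-dithian-2-yl]-3-methylpenta-2,4-dien-1-ol
Product: 12 tert-butyl{[(1S,2E)-1-[2-(2,2-diethoxyethyl)-1,3-dithian-2-yl]-3-methylpenta-2,4-dien-1-yl]oxy}dimethylsilane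
Conditions: TBSOTf (1.3 equiv), 2,6-lutidine, CH2Cl2, −78 °C
Reagents that add atoms: tert-butyldimethylsilyl trifluoromethanesulfonate, CC(C)(C)[Si](C)(C)OS(=O)(=O)C(F)(F)F
Why: a silyl triflate silylates the hindered secondary alcohol at −78 °C, faster than it can attack the acetal; the bulky silyl ether later reinforces the facial bias of the cycloaddition.

Step 8
Reactants: 12 tert-butyl{[(1S,2E)-1-[2-(2,2-diethoxyethyl)-1,3-dithian-2-yl]-3-methylpenta-2,4-dien-1-yl]oxy}dimethylsilane
Product: 14 {2-[(1S,2E)-1-{[tert-butyl(dimethyl)silyl]oxy}-3-methylpenta-2,4-dien-1-yl]-1,3-dithian-2-yl}acetaldehyde, via collidinium salt 13 (not isolated)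
Conditions: Et3SiOTf, 2,4,6-collidine, CH2Cl2, 0 °C; then H2O, rt
Reagents that add atoms: water, O
Why: silyl-triflate/collidine cleavage of an aldehyde acetal; the triflate removes one ethoxy group, collidine traps the oxocarbenium ion as 13, and water releases the aldehyde. No protic acid is present, so the dienylic silyl ether next to the thioacetal is not ionised.

Step 9
Reactants: 14 {2-[(1S,2E)-1-{[tert-butyl(dimethyl)silyl]oxy}-3-methylpenta-2,4-dien-1-yl]-1,3-dithian-2-yl}acetaldehyde; 15 1-(triphenylphosphoranylidene)propan-2-one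
Product: 16 (3E)-5-{2-[(1S,2E)-1-{[tert-butyl(dimethyl)silyl]oxy}-3-methylpenta-2,4-dien-1-yl]-1,3-dithian-2-yl}pent-3-en-2-one
Conditions: CH2Cl2, rt
Reagents that add atoms: none
Why: Wittig olefination with a stabilised ylide should give the (E)-enone under neutral conditions; room temperature avoids an uncontrolled thermal cycloaddition.

Step 10
Reactants: 16 (3E)-5-{2-[(1S,2E)-1-{[tert-butyl(dimethyl)silyl]oxy}-3-methylpenta-2,4-dien-1-yl]-1,3-dithian-2-yl}pent-3-en-2-one
Product: 17 1-[(1'S,3a'S,4'S,7a'S)-1'-{[tert-butyl(dimethyl)silyl]oxy}-7'-methyl-1',3',3a',4',5',7a'-hexahydrospiro[1,3-dithiane-2,2'-inden]-4'-yl]ethan-1-one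
Conditions: Me2AlCl (1.5 equiv), CH2Cl2, −78 → −20 °C; aq. work-up
Reagents that add atoms: none
Why: Concerted, asynchronous [4+2] cycloaddition in which Me2AlCl on the enone oxygen lowers the dienophile LUMO; the closest known reaction type is the Lewis-acid-promoted intramolecular Diels–Alder reaction of terminally activated (E)-1,6,8-nonatrienes to trans-fused bicyclo[4.3.0]nonenes. Ring B closes as the cycloadduct ring (both new σ-bonds, C3a–C7a and C4–C5, lie in it) and ring A closes in the fused mode through the tether C1–C2–C3 when the C3a–C7a bond forms. C4 and C3a: their trans relation is the suprafacial transfer of the (E)-enone geometry. C3a/C7a: the trans fusion follows from the transition state with the aluminium-bound acetyl group endo and the tether exo, which the Lewis acid should favour over the cis-fused alternative. Diene face, hence absolute configuration: the (S)-silyloxy carbon keeps its hydrogen in the diene plane beside the cis methyl group (allylic 1,3-strain), so the tether reaches the dienophile over one face only and the silyl ether ends up on the α-face, cis to H7a. The selectivities needed are endo/exo and diene face; regiochemistry is fixed by the tether, the thioacetal adds a gem-disubstituent effect that favours folding, and the low temperature protects the dienylic silyl ether.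

Step 11
Reactants: 17 1-[(1'S,3a'S,4'S,7a'S)-1'-{[tert-butyl(dimethyl)silyl]oxy}-7'-methyl-1',3',3a',4',5',7a'-hexahydrospiro[1,3-dithiane-2,2'-inden]-4'-yl]ethan-1-one
Product: 18 tert-butyl(dimethyl){[(1'S,3a'R,4'S,7a'S)-7'-methyl-4'-(prop-1-en-2-yl)-1',3',3a',4',5',7a'-hexahydrospiro[1,3-dithiane-2,2'-inden]-1'-yl]oxy}silane
Conditions: Ph3PCH3Br, KOtBu, THF, 0 °C → rt
Reagents that add atoms: methyltriphenylphosphonium bromide, C[P+](c1ccccc1)(c1ccccc1)c1ccccc1.[Br-]
Why: Wittig methylenation of the only free carbonyl group (the ring ketone is still a thioacetal); C4 already holds the stable equatorial configuration, so reversible enolisation by the ylide is harmless.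

Step 12
Reactants: 18 tert-butyl(dimethyl){[(1'S,3a'R,4'S,7a'S)-7'-methyl-4'-(prop-1-en-2-yl)-1',3',3a',4',5',7a'-hexahydrospiro[1,3-dithiane-2,2'-inden]-1'-yl]oxy}silane
Product: 19 tert-butyl(dimethyl){[(1'S,3a'R,4'R,7a'S)-7'-methyl-4'-(propan-2-yl)-1',3',3a',4',5',7a'-hexahydrospiro[1,3-dithiane-2,2'-inden]-1'-yl]oxy}silane
Conditions: 2-nitrobenzenesulfonylhydrazide, Et3N, CH2Cl2, rt
Reagents that add atoms: none
Why: diimide reduction; diimide transfers hydrogen to the 1,1-disubstituted alkene much faster than to the trisubstituted ring alkene, and, being metal-free, is indifferent to sulfur.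

Step 13
Reactants: 19 tert-butyl(dimethyl){[(1'S,3a'R,4'R,7a'S)-7'-methyl-4'-(propan-2-yl)-1',3',3a',4',5',7a'-hexahydrospiro[1,3-dithiane-2,2'-inden]-1'-yl]oxy}silane
Product: 20 (1S,3aR,4R,7aS)-1-{[tert-butyl(dimethyl)silyl]oxy}-7-methyl-4-(propan-2-yl)-1,3,3a,4,5,7a-hexahydro-2H-inden-2-one
Conditions: MeI, CaCO3, MeCN/H2O 9:1, 45 °C
Reagents that add atoms: water, O
Why: thioacetal hydrolysis by S-methylation under carbonate buffering; neither the silyl ether nor the ring alkene reacts with methyl iodide.

Step 14
Reactants: 20 (1S,3aR,4R,7aS)-1-{[tert-butyl(dimethyl)silyl]oxy}-7-methyl-4-(propan-2-yl)-1,3,3a,4,5,7a-hexahydro-2H-inden-2-one; 21 acetaldehyde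
Product: 24 (1S,3R,3aR,4R,7aS)-1-{[tert-butyl(dimethyl)silyl]oxy}-3-[(1S)-1-hydroxyethyl]-7-methyl-4-(propan-2-yl)-1,3,3a,4,5,7a-hexahydro-2H-inden-2-one, via lithium enolate 22 (not isolated), via triisopropoxytitanium enolate 23 (not isolated)
Conditions: LiN(iPr)2, THF, −78 °C; ClTi(OiPr)3, −78 → −40 °C; 21, −78 °C; aq. NH4Cl
Reagents that add atoms: none
Why: aldol addition of a titanium enolate; kinetic deprotonation should occur at the C3 methylene and not at the hindered silyloxy-bearing C1, and triisopropoxytitanium enolates of cyclic ketones are syn-selective although the enolate geometry is fixed as E. The aldehyde should add to C3 anti to the C3a–C4 bond, which places the arm trans and gives 3R,1'S.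

Step 15
Reactants: 24 (1S,3R,3aR,4R,7aS)-1-{[tert-butyl(dimethyl)silyl]oxy}-3-[(1S)-1-hydroxyethyl]-7-methyl-4-(propan-2-yl)-1,3,3a,4,5,7a-hexahydro-2H-inden-2-one
Product: 25 (1S,3R,3aR,4R,7aS)-3-[(1S)-1-(acetyloxy)ethyl]-1-{[tert-butyl(dimethyl)silyl]oxy}-7-methyl-4-(propan-2-yl)-1,3,3a,4,5,7a-hexahydro-2H-inden-2-one
Conditions: Ac2O, pyridine, DMAP (cat.), CH2Cl2, 0 °C
Reagents that add atoms: acetic anhydride, CC(=O)OC(C)=O
Why: acylation of the secondary alcohol under weak base at 0 °C, chosen to stay below the threshold for retro-aldol or E1cB loss of the new acetate.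

Step 16
Reactants: 25 (1S,3R,3aR,4R,7aS)-3-[(1S)-1-(acetyloxy)ethyl]-1-{[tert-butyl(dimethyl)silyl]oxy}-7-methyl-4-(propan-2-yl)-1,3,3a,4,5,7a-hexahydro-2H-inden-2-one
Product: 26 (1S,3R,3aR,4R,7aS)-3-[(1S)-1-(acetyloxy)ethyl]-1-hydroxy-7-methyl-4-(propan-2-yl)-1,3,3a,4,5,7a-hexahydro-2H-inden-2-one
Conditions: HF·pyridine, pyridine, THF, 0 °C → rt
Reagents that add atoms: none
Why: fluoride-mediated desilylation in a buffered, non-basic medium, so that the β-acetoxy ketone is not eliminated and the α-ketol is not equilibrated.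

Step 17
Reactants: 26 (1S,3R,3aR,4R,7aS)-3-[(1S)-1-(acetyloxy)ethyl]-1-hydroxy-7-methyl-4-(propan-2-yl)-1,3,3a,4,5,7a-hexahydro-2H-inden-2-one
Product: 27 (1S,3R,3aR,4R,6S,7R,7aR)-3-[(1S)-1-(acetyloxy)ethyl]-6,7-epoxy-1-hydroxy-7-methyl-4-(propan-2-yl)octahydro-2H-inden-2-one
Conditions: mCPBA, CH2Cl2, 0 °C
Reagents that add atoms: 3-chloroperoxybenzoic acid, OOC(=O)c1cccc(Cl)c1
Why: hydroxyl-directed peracid epoxidation of a homoallylic alcohol; the free α-hydroxyl at C1 lies beside C7 and should hydrogen-bond the peracid and deliver oxygen to the α-face, which sets C6 (S) and C7. The trisubstituted alkene should react well before any Baeyer–Villiger oxidation of the ketone.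

Step 18
Reactants: 27 (1S,3R,3aR,4R,6S,7R,7aR)-3-[(1S)-1-(acetyloxy)ethyl]-6,7-epoxy-1-hydroxy-7-methyl-4-(propan-2-yl)octahydro-2H-inden-2-one; 28 (2R)-2-methylbutanoic acid
Product: 29 (1R,3R,3aR,4R,6S,7R,7aR)-3-[(1S)-1-(acetyloxy)ethyl]-6,7-epoxy-7-methyl-2-oxo-4-(propan-2-yl)octahydro-1H-inden-1-yl (2R)-2-methylbutanoate
Conditions: PPh3, DIAD (added last), toluene, 0 °C → rt
Reagents that add atoms: none
Why: Mitsunobu esterification; SN2 displacement at the carbonyl-activated C1 inverts it to the required 1R configuration, and no anti-periplanar hydrogen is available for elimination because H7a is cis to the leaving oxygen. The acid stereocentre is not touched, since the acid is never activated as an acyl donor.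

Step 19
Reactants: 29 (1R,3R,3aR,4R,6S,7R,7aR)-3-[(1S)-1-(acetyloxy)ethyl]-6,7-epoxy-7-methyl-2-oxo-4-(propan-2-yl)octahydro-1H-inden-1-yl (2R)-2-methylbutanoate
Product: 30 (1R,3R,3aR,4R,6S,7aS)-3-[(1S)-1-(acetyloxy)ethyl]-6-hydroxy-7-methylidene-2-oxo-4-(propan-2-yl)octahydro-1H-inden-1-yl (2R)-2-methylbutanoate
Conditions: (C5H5)2TiCl2 (2.5 equiv), Mn dust, THF, rt; then 29; aq. NaH2PO4
Reagents that add atoms: none
Why: epoxide-to-allylic-alcohol isomerisation by trivalent titanium; (C5H5)2TiCl should cleave the tertiary C7–O bond homolytically and a second equivalent removes a hydrogen from the C7 methyl group of the radical, giving the exocyclic alkene. The C6–O bond is never broken, so C6 keeps the configuration set in step 17, and the medium is neutral towards the three esters.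

Step 20
Reactants: 30 (1R,3R,3aR,4R,6S,7aS)-3-[(1S)-1-(acetyloxy)ethyl]-6-hydroxy-7-methylidene-2-oxo-4-(propan-2-yl)octahydro-1H-inden-1-yl (2R)-2-methylbutanoate; 31 (2E)-3-methylpent-2-enoic acid
Product: 32 (1R,3R,3aR,4R,6S,7aS)-3-[(1S)-1-(acetyloxy)ethyl]-7-methylidene-1-{[(2R)-2-methylbutanoyl]oxy}-2-oxo-4-(propan-2-yl)octahydro-1H-inden-6-yl (2E)-3-methylpent-2-enoate
Conditions: DCC, DMAP (0.2 equiv), CH2Cl2, 0 °C → rt
Reagents that add atoms: none
Why: Steglich esterification of the axial allylic alcohol with retention at C6; catalytic DMAP at low temperature is chosen to limit deconjugation of the acyl donor and loss of the acetate.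

## Compound list

1 | 1,3-dithiane | C1CSCSC1 | starting material
2 | 2-bromo-1,1-diethoxyethane | CCOC(CBr)OCC | starting material
3 | 2-lithio-1,3-dithiane | [Li]C1SCCCS1 | intermediate
4 | 2-(2,2-diethoxyethyl)-1,3-dithiane | CCOC(CC1SCCCS1)OCC | intermediate
5 | (2E)-3-methylpent-2-en-4-yn-1-ol | C#C/C(C)=C/CO | starting material
6 | (2E)-3-methylpenta-2,4-dien-1-ol | C=C/C(C)=C/CO | intermediate
7 | (2E)-3-methylpenta-2,4-dienal | C=C/C(C)=C/C=O | intermediate
8 | 2-lithio-2-(2,2-diethoxyethyl)-1,3-dithiane | [Li]C1(CC(OCC)OCC)SCCCS1 | intermediate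
9 | rac-(2E)-1-[2-(2,2-diethoxyethyl)-1,3-dithian-2-yl]-3-methylpenta-2,4-dien-1-ol | CCOC(CC1(SCCCS1)C(O)/C=C(\C)C=C)OCC | intermediate
10 | (2E)-1-[2-(2,2-diethoxyethyl)-1,3-dithian-2-yl]-3-methylpenta-2,4-dien-1-one | CCOC(CC1(SCCCS1)C(=O)/C=C(\C)C=C)OCC | intermediate
11 | (1S,2E)-1-[2-(2,2-diethoxyethyl)-1,3-dithian-2-yl]-3-methylpenta-2,4-dien-1-ol | CCOC(CC1(SCCCS1)[C@@H](O)/C=C(\C)C=C)OCC | intermediate
12 | tert-butyl{[(1S,2E)-1-[2-(2,2-diethoxyethyl)-1,3-dithian-2-yl]-3-methylpenta-2,4-dien-1-yl]oxy}dimethylsilane | CCOC(CC1(SCCCS1)[C@@H](O[Si](C)(C)C(C)(C)C)/C=C(\C)C=C)OCC | intermediate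
13 | 1-(2-{2-[(1S,2E)-1-{[tert-butyl(dimethyl)silyl]oxy}-3-methylpenta-2,4-dien-1-yl]-1,3-dithian-2-yl}-1-ethoxyethyl)-2,4,6-trimethylpyridinium trifluoromethanesulfonate (both epimers at the N,O-acetal carbon) | CCOC(CC1(SCCCS1)[C@@H](O[Si](C)(C)C(C)(C)C)/C=C(\C)C=C)[n+]1c(C)cc(C)cc1C.[O-]S(=O)(=O)C(F)(F)F | intermediate
14 | {2-[(1S,2E)-1-{[tert-butyl(dimethyl)silyl]oxy}-3-methylpenta-2,4-dien-1-yl]-1,3-dithian-2-yl}acetaldehyde | O=CCC1(SCCCS1)[C@@H](O[Si](C)(C)C(C)(C)C)/C=C(\C)C=C | intermediate
15 | 1-(triphenylphosphoranylidene)propan-2-one | CC(=O)C=P(c1ccccc1)(c1ccccc1)c1ccccc1 | starting material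
16 | (3E)-5-{2-[(1S,2E)-1-{[tert-butyl(dimethyl)silyl]oxy}-3-methylpenta-2,4-dien-1-yl]-1,3-dithian-2-yl}pent-3-en-2-one | CC(=O)/C=C/CC1(SCCCS1)[C@@H](O[Si](C)(C)C(C)(C)C)/C=C(\C)C=C | intermediate
17 | 1-[(1'S,3a'S,4'S,7a'S)-1'-{[tert-butyl(dimethyl)silyl]oxy}-7'-methyl-1',3',3a',4',5',7a'-hexahydrospiro[1,3-dithiane-2,2'-inden]-4'-yl]ethan-1-one | CC1=CC[C@H](C(C)=O)[C@H]2CC3(SCCCS3)[C@@H](O[Si](C)(C)C(C)(C)C)[C@H]12 | intermediate
18 | tert-butyl(dimethyl){[(1'S,3a'R,4'S,7a'S)-7'-methyl-4'-(prop-1-en-2-yl)-1',3',3a',4',5',7a'-hexahydrospiro[1,3-dithiane-2,2'-inden]-1'-yl]oxy}silane | CC1=CC[C@H](C(C)=C)[C@H]2CC3(SCCCS3)[C@@H](O[Si](C)(C)C(C)(C)C)[C@H]12 | intermediate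
19 | tert-butyl(dimethyl){[(1'S,3a'R,4'R,7a'S)-7'-methyl-4'-(propan-2-yl)-1',3',3a',4',5',7a'-hexahydrospiro[1,3-dithiane-2,2'-inden]-1'-yl]oxy}silane | CC1=CC[C@H](C(C)C)[C@H]2CC3(SCCCS3)[C@@H](O[Si](C)(C)C(C)(C)C)[C@H]12 | intermediate
20 | (1S,3aR,4R,7aS)-1-{[tert-butyl(dimethyl)silyl]oxy}-7-methyl-4-(propan-2-yl)-1,3,3a,4,5,7a-hexahydro-2H-inden-2-one | CC1=CC[C@H](C(C)C)[C@H]2CC(=O)[C@@H](O[Si](C)(C)C(C)(C)C)[C@H]12 | intermediate
21 | acetaldehyde | CC=O | starting material
22 | lithium enolate of 20 (C2=C3 double bond, lithium on the C2 oxygen) | CC1=CC[C@H](C(C)C)[C@H]2C=C(O[Li])[C@@H](O[Si](C)(C)C(C)(C)C)[C@H]12 | intermediate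
23 | triisopropoxytitanium enolate of 20 (C2=C3 double bond, titanium on the C2 oxygen) | CC1=CC[C@H](C(C)C)[C@H]2C=C(O[Ti](OC(C)C)(OC(C)C)OC(C)C)[C@@H](O[Si](C)(C)C(C)(C)C)[C@H]12 | intermediate
24 | (1S,3R,3aR,4R,7aS)-1-{[tert-butyl(dimethyl)silyl]oxy}-3-[(1S)-1-hydroxyethyl]-7-methyl-4-(propan-2-yl)-1,3,3a,4,5,7a-hexahydro-2H-inden-2-one | CC1=CC[C@H](C(C)C)[C@H]2[C@H]([C@H](C)O)C(=O)[C@@H](O[Si](C)(C)C(C)(C)C)[C@H]12 | intermediate
25 | (1S,3R,3aR,4R,7aS)-3-[(1S)-1-(acetyloxy)ethyl]-1-{[tert-butyl(dimethyl)silyl]oxy}-7-methyl-4-(propan-2-yl)-1,3,3a,4,5,7a-hexahydro-2H-inden-2-one | CC1=CC[C@H](C(C)C)[C@H]2[C@H]([C@H](C)OC(C)=O)C(=O)[C@@H](O[Si](C)(C)C(C)(C)C)[C@H]12 | intermediate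
26 | (1S,3R,3aR,4R,7aS)-3-[(1S)-1-(acetyloxy)ethyl]-1-hydroxy-7-methyl-4-(propan-2-yl)-1,3,3a,4,5,7a-hexahydro-2H-inden-2-one | CC1=CC[C@H](C(C)C)[C@H]2[C@H]([C@H](C)OC(C)=O)C(=O)[C@@H](O)[C@H]12 | intermediate
27 | (1S,3R,3aR,4R,6S,7R,7aR)-3-[(1S)-1-(acetyloxy)ethyl]-6,7-epoxy-1-hydroxy-7-methyl-4-(propan-2-yl)octahydro-2H-inden-2-one (epoxide oxygen on the face of the C1 hydroxyl) | C[C@]12O[C@H]1C[C@H](C(C)C)[C@H]3[C@H]([C@H](C)OC(C)=O)C(=O)[C@@H](O)[C@H]23 | intermediate
28 | (2R)-2-methylbutanoic acid | CC[C@@H](C)C(=O)O | starting material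
29 | (1R,3R,3aR,4R,6S,7R,7aR)-3-[(1S)-1-(acetyloxy)ethyl]-6,7-epoxy-7-methyl-2-oxo-4-(propan-2-yl)octahydro-1H-inden-1-yl (2R)-2-methylbutanoate | C[C@]12O[C@H]1C[C@H](C(C)C)[C@H]3[C@H]([C@H](C)OC(C)=O)C(=O)[C@H](OC(=O)[C@H](C)CC)[C@H]23 | intermediate
30 | (1R,3R,3aR,4R,6S,7aS)-3-[(1S)-1-(acetyloxy)ethyl]-6-hydroxy-7-methylidene-2-oxo-4-(propan-2-yl)octahydro-1H-inden-1-yl (2R)-2-methylbutanoate | C=C1[C@@H]2[C@H]([C@H]([C@H](C)OC(C)=O)C(=O)[C@@H]2OC(=O)[C@H](C)CC)[C@@H](C(C)C)C[C@@H]1O | intermediate
31 | (2E)-3-methylpent-2-enoic acid | CC/C(C)=C/C(=O)O | starting material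
32 | (1R,3R,3aR,4R,6S,7aS)-3-[(1S)-1-(acetyloxy)ethyl]-7-methylidene-1-{[(2R)-2-methylbutanoyl]oxy}-2-oxo-4-(propan-2-yl)octahydro-1H-inden-6-yl (2E)-3-methylpent-2-enoate (CNP0289166.2) | C=C1[C@@H]2[C@H]([C@H]([C@H](C)OC(C)=O)C(=O)[C@@H]2OC(=O)[C@H](C)CC)[C@@H](C(C)C)C[C@@H]1OC(=O)/C=C(\C)CC | target

## Step count and least certain steps

Total step count: 20. Longest linear sequence: 19 steps (5 → 6 → 7 → 9 → … → 32; the branch from 1 joins at step 4).

Step 10 (key step). The most likely failure is erosion of endo selectivity, with the tether-endo transition state giving cis-fused material, because the three-atom tether only weakly separates the two modes. A second risk is ionisation of the dienylic C–O bond if aluminium binds the silyl ether or sulfur instead of the enone. Fallback, from 14 back to 17: 14 is olefinated with Ph3P=CHCHO to the (2E)-trienal F1. F1 is cyclised by iminium-ion catalysis with a chiral imidazolidinone salt (the catalyst enantiomer that reinforces the substrate bias, MeCN/H2O, no Lewis acid) to the bicyclic aldehyde F2. MeMgBr then gives the carbinol F3, and Parikh–Doering oxidation (SO3·pyridine, DMSO, iPr2NEt) returns the methyl ketone 17.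

Step 6. The most likely failure is weak or reversed facial discrimination, because the planar dienyl group may compete with the thioacetal carbon for the role of the large substituent; slow reduction of the hindered ketone could also let uncatalysed background reduction intervene. Fallback, from 9 back to 11 (bypassing steps 5 and 6): racemic 9 is esterified with (2S)-2-methoxy-2-phenylacetic acid (DCC, DMAP), the diastereomers are separated by chromatography, and the ester of the (S)-carbinol, mandelate F4, is cleaved with iBu2AlH at −78 °C to give 11.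

Step 14. The most likely failure is poor syn/anti discrimination, because a closed chair transition state of the fixed E-enolate (anti) competes with the syn-selective pathway, and acetaldehyde is a small, undemanding partner. Retro-aldol on work-up is a second risk.

Step 17. The most likely failure is insufficient facial selectivity, because the directing hydroxyl is also hydrogen-bonded to the neighbouring ketone; slow Baeyer–Villiger oxidation is a minor risk. Fallback, from 25 back to 32, with steric control and a second inversion: 25 is epoxidised with mCPBA while the bulky silyl ether still shields the α-face, giving the β-epoxide F5. HF·pyridine frees the ketol F6, and Mitsunobu reaction with 28 gives the C1-inverted ester F7. Trivalent-titanium isomerisation as in step 19 gives the equatorial allylic alcohol F8 (6R). A Mitsunobu reaction with 31 then inverts C6 and gives 32 directly.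

Step 19. The most likely failures are electron transfer from titanium to the chelating α-acyloxy ketone (reductive loss of the C1 ester), hydrogen abstraction at C7a instead of the methyl group, and simple reduction of the tertiary radical. Fallback, from 27 back to 32, so that titanium meets only an α-silyloxy ketone: 27 is silylated (Et3SiCl, imidazole) to the triethylsilyl ether F9. Titanium isomerisation gives the allylic alcohol F10, and Steglich esterification with 31 gives the C6 ester F11. HF·pyridine then frees the ketol F12, and the Mitsunobu reaction with 28 is run last to give 32.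

## Further compounds

F1 | step 10 | (2E)-4-{2-[(1S,2E)-1-{[tert-butyl(dimethyl)silyl]oxy}-3-methylpenta-2,4-dien-1-yl]-1,3-dithian-2-yl}but-2-enal | O=C/C=C/CC1(SCCCS1)[C@@H](O[Si](C)(C)C(C)(C)C)/C=C(\C)C=C
F2 | step 10 | (1'S,3a'S,4'S,7a'S)-1'-{[tert-butyl(dimethyl)silyl]oxy}-7'-methyl-1',3',3a',4',5',7a'-hexahydrospiro[1,3-dithiane-2,2'-indene]-4'-carbaldehyde | CC1=CC[C@H](C=O)[C@H]2CC3(SCCCS3)[C@@H](O[Si](C)(C)C(C)(C)C)[C@H]12
F3 | step 10 | 1-[1'-{[tert-butyl(dimethyl)silyl]oxy}-7'-methyl-1',3',3a',4',5',7a'-hexahydrospiro[1,3-dithiane-2,2'-inden]-4'-yl]ethan-1-ol, ring stereocentres as in 17, both carbinol epimers | CC1=CC[C@H](C(C)O)[C@H]2CC3(SCCCS3)[C@@H](O[Si](C)(C)C(C)(C)C)[C@H]12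
F4 | step 6 | (1S,2E)-1-[2-(2,2-diethoxyethyl)-1,3-dithian-2-yl]-3-methylpenta-2,4-dien-1-yl (2S)-2-methoxy-2-phenylacetate | CCOC(CC1(SCCCS1)[C@@H](OC(=O)[C@@H](OC)c1ccccc1)/C=C(\C)C=C)OCC
F5 | step 17 | (1S,3R,3aR,4R,6R,7S,7aR)-3-[(1S)-1-(acetyloxy)ethyl]-1-{[tert-butyl(dimethyl)silyl]oxy}-6,7-epoxy-7-methyl-4-(propan-2-yl)octahydro-2H-inden-2-one (epoxide anti to the silyl ether) | C[C@@]12O[C@@H]1C[C@H](C(C)C)[C@H]3[C@H]([C@H](C)OC(C)=O)C(=O)[C@@H](O[Si](C)(C)C(C)(C)C)[C@H]23
F6 | step 17 | (1S,3R,3aR,4R,6R,7S,7aR)-3-[(1S)-1-(acetyloxy)ethyl]-6,7-epoxy-1-hydroxy-7-methyl-4-(propan-2-yl)octahydro-2H-inden-2-one | C[C@@]12O[C@@H]1C[C@H](C(C)C)[C@H]3[C@H]([C@H](C)OC(C)=O)C(=O)[C@@H](O)[C@H]23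
F7 | step 17 | (1R,3R,3aR,4R,6R,7S,7aR)-3-[(1S)-1-(acetyloxy)ethyl]-6,7-epoxy-7-methyl-2-oxo-4-(propan-2-yl)octahydro-1H-inden-1-yl (2R)-2-methylbutanoate | C[C@@]12O[C@@H]1C[C@H](C(C)C)[C@H]3[C@H]([C@H](C)OC(C)=O)C(=O)[C@H](OC(=O)[C@H](C)CC)[C@H]23
F8 | step 17 | (1R,3R,3aR,4R,6R,7aS)-3-[(1S)-1-(acetyloxy)ethyl]-6-hydroxy-7-methylidene-2-oxo-4-(propan-2-yl)octahydro-1H-inden-1-yl (2R)-2-methylbutanoate | C=C1[C@@H]2[C@H]([C@H]([C@H](C)OC(C)=O)C(=O)[C@@H]2OC(=O)[C@H](C)CC)[C@@H](C(C)C)C[C@H]1O
F9 | step 19 | (1S,3R,3aR,4R,6S,7R,7aR)-3-[(1S)-1-(acetyloxy)ethyl]-6,7-epoxy-7-methyl-4-(propan-2-yl)-1-[(triethylsilyl)oxy]octahydro-2H-inden-2-one | C[C@]12O[C@H]1C[C@H](C(C)C)[C@H]3[C@H]([C@H](C)OC(C)=O)C(=O)[C@@H](O[Si](CC)(CC)CC)[C@H]23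
F10 | step 19 | (1S,3R,3aR,4R,6S,7aS)-3-[(1S)-1-(acetyloxy)ethyl]-6-hydroxy-7-methylidene-4-(propan-2-yl)-1-[(triethylsilyl)oxy]octahydro-2H-inden-2-one | C=C1[C@@H]2[C@H]([C@H]([C@H](C)OC(C)=O)C(=O)[C@H]2O[Si](CC)(CC)CC)[C@@H](C(C)C)C[C@@H]1O
F11 | step 19 | (1S,3R,3aR,4R,6S,7aS)-3-[(1S)-1-(acetyloxy)ethyl]-7-methylidene-2-oxo-4-(propan-2-yl)-1-[(triethylsilyl)oxy]octahydro-1H-inden-6-yl (2E)-3-methylpent-2-enoate | C=C1[C@@H]2[C@H]([C@H]([C@H](C)OC(C)=O)C(=O)[C@H]2O[Si](CC)(CC)CC)[C@@H](C(C)C)C[C@@H]1OC(=O)/C=C(\C)CC
F12 | step 19 | (1S,3R,3aR,4R,6S,7aS)-3-[(1S)-1-(acetyloxy)ethyl]-1-hydroxy-7-methylidene-2-oxo-4-(propan-2-yl)octahydro-1H-inden-6-yl (2E)-3-methylpent-2-enoate | C=C1[C@@H]2[C@H]([C@H]([C@H](C)OC(C)=O)C(=O)[C@H]2O)[C@@H](C(C)C)C[C@@H]1OC(=O)/C=C(\C)CC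
A1 | alternative 1 | cyclopentanone ynal: 2-ethynyl cyclopentanone carrying the silyloxyethyl arm and the 3-isopropyl-4-oxobutyl chain, stereocentres as in the SMILES | C#C[C@@H]1[C@H]([C@H]([C@H](C)O[Si](C)(C)C(C)(C)C)C(=O)C1)[C@@H](C(C)C)CC=O
A2 | alternative 1 | trans-hydrindanone with exocyclic methylene and equatorial triethylsilyl ether at C6 | C=C1[C@@H]2[C@H]([C@H]([C@H](C)O[Si](C)(C)C(C)(C)C)C(=O)C2)[C@@H](C(C)C)C[C@H]1O[Si](CC)(CC)CC
A3 | alternative 2 | 4-(propan-2-yl)cyclohexan-1-one | CC(C)C1CCC(=O)CC1
A4 | alternative 2 | α-diazo-β-keto ester on the ketal-protected cyclohexane, stereocentres as in the SMILES | O1CCOC12[C@@H]([C@@H](O[Si](C)(C)C(C)(C)C)C(=O)C(=[N+]=[N-])C(=O)OCC)C[C@@H](C(C)C)CC2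
A5 | alternative 2 | trans-fused bicyclic β-keto ester with dioxolane at C7 and silyl ether at C1 | O1CCOC12[C@@H]3[C@H]([C@H](C(=O)OCC)C(=O)[C@@H]3O[Si](C)(C)C(C)(C)C)[C@@H](C(C)C)CC2
A6 | alternative 3 | acetonide-templated 1,7-enyne with vinyl group, internal alkyne and silyloxyethyl terminus, stereocentres as in the SMILES | CC1(C)OC[C@H](C=C)[C@@H](O1)C[C@H](C(C)C)C#C[C@H](C)O[Si](C)(C)C(C)(C)C
A7 | alternative 3 | bicyclic cyclopentenone acetonide | CC1(C)OC[C@H]2[C@@H](O1)C[C@H](C(C)C)C3=C([C@H](C)O[Si](C)(C)C(C)(C)C)C(=O)C[C@H]23
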